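**Retrosynthetic overview**
- The flavone rings A, B and C come intact from luteolin; the last step only removes three benzyl ethers by neutral hydrogenolysis.
- The aryl–CH2 bond is cut to 6-iodo-7,3′,4′-tri-O-benzylluteolin and a (2-silyloxy-2,6,6-trimethylcyclohexyl)methylzinc iodide (Negishi coupling).
- The alkyl iodide goes back to a trans-1,3-diol and then to a trans-fused six-membered cyclic carbonate.
- Key bond: the tertiary C–O bond. It forms when the carbonyl oxygen of geranyl tert-butyl carbonate captures the tertiary cation in a chiral-acid-controlled, proton-initiated ring closure, which fixes both stereocenters (O trans to CH2).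
- Ring order: the cyclohexane and the cyclic carbonate close in that one step (the carbonate is opened afterwards); no other ring is built.

Assumption: the (S,S)-enantiomer of the IDPi catalyst is taken to give the (4aR,8aS)-carbonate; if the sense of induction is the opposite, the (R,R)-catalyst is used.

**Route**

Step 1
Reactants: 1 luteolin
Product: 2 7-(benzyloxy)-2-[3,4-bis(benzyloxy)phenyl]-5-hydroxy-4H-chromen-4-one
Conditions: BnBr (3.2 equiv), K2CO3, DMF, 25→50 °C
Reagents that add atoms: benzyl bromide, BrCc1ccccc1
Why: Williamson ether synthesis alkylates the 7-, 3′- and 4′-hydroxyls while the 5-hydroxyl, hydrogen-bonded to the C4 carbonyl, stays free; no stereocenter is formed.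

Step 2
Reactants: 2 7-(benzyloxy)-2-[3,4-bis(benzyloxy)phenyl]-5-hydroxy-4H-chromen-4-one
Product: 3 7-(benzyloxy)-2-[3,4-bis(benzyloxy)phenyl]-5-hydroxy-6-iodo-4H-chromen-4-one
Conditions: BnMe3N·ICl2 (1.1 equiv), CaCO3, CH2Cl2/MeOH (5:2), rt
Reagents that add atoms: benzyltrimethylammonium dichloroiodate, C[N+](C)(C)Cc1ccccc1.Cl[I-]Cl
Why: Electrophilic aromatic iodination in which the free, chelated 5-hydroxyl directs the iodonium equivalent to its ortho position C6 of the phloroglucinol-type ring A (5-hydroxy-7-alkoxyflavones react at C6), with CaCO3 taking up the HCl; no stereocenter is formed.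

Step 3
Reactants: 4 geraniol
Product: 5 tert-butyl (2E)-3,7-dimethylocta-2,6-dien-1-yl carbonate
Conditions: Boc2O (1.3 equiv), DMAP (10 mol %), CH2Cl2, 0 °C→rt
Reagents that add atoms: di-tert-butyl dicarbonate, CC(C)(C)OC(=O)OC(=O)OC(C)(C)C
Why: DMAP-catalysed O-acylation (Boc protection) of the primary allylic alcohol installs the internal oxygen nucleophile and leaves the (E)-alkene geometry untouched.

Step 4
Reactants: 5 tert-butyl (2E)-3,7-dimethylocta-2,6-dien-1-yl carbonate
Product: 7 (1S,2R)-2-(hydroxymethyl)-1,3,3-trimethylcyclohexan-1-ol, via trans-fused cyclic carbonate 6 (not isolated)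
Conditions: (S,S)-IDPi (confined BINOL-derived imidodiphosphorimidate acid, 3 mol %), perfluoro-tert-butanol/CHCl3 (4:1), −20 °C; concentrate; K2CO3 (0.3 equiv), MeOH, rt
Reagents that add atoms: none
Why: Proposed new method: the confined chiral Brønsted acid folds the substrate into a chair, protonates the terminal trisubstituted alkene, the (E)-2,3-alkene closes the carbocycle and the Boc carbonyl oxygen captures the tertiary cation anti to the new ring bond (Stork–Eschenmoser), so the tertiary C–O bond and the trans O/CH2O relationship are set stereospecifically while the catalyst pocket fixes the absolute configuration and loss of isobutene returns the proton; the closest known reactions are IDPi-catalysed proton-initiated polyene cyclizations terminated by a hydroxyl group and carbonate-terminated cation–olefin cyclizations started from epoxides or halonium ions; K2CO3/MeOH then transesterifies the carbonate to the diol without touching either stereocenter.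

Step 5
Reactants: 7 (1S,2R)-2-(hydroxymethyl)-1,3,3-trimethylcyclohexan-1-ol
Product: 9 {[(1S,2S)-2-(iodomethyl)-1,3,3-trimethylcyclohexyl]oxy}trimethylsilane, via hydroxy iodide 8 (not isolated)
Conditions: I2, PPh3, imidazole, toluene/MeCN, 0→60 °C; then Me3SiCl, rt
Reagents that add atoms: iodine, II; chlorotrimethylsilane, C[Si](C)(C)Cl
Why: Appel-type (Garegg–Samuelsson) iodination converts only the primary hydroxyl by SN2 displacement of its alkoxyphosphonium, the hindered tertiary hydroxyl is then silylated to mask it for the organozinc step, and neither stereocenter is touched.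

Step 6
Reactants: 9 {[(1S,2S)-2-(iodomethyl)-1,3,3-trimethylcyclohexyl]oxy}trimethylsilane; 3 7-(benzyloxy)-2-[3,4-bis(benzyloxy)phenyl]-5-hydroxy-6-iodo-4H-chromen-4-one
Product: 12 7-(benzyloxy)-2-[3,4-bis(benzyloxy)phenyl]-5-hydroxy-6-{[(1S,2S)-2-hydroxy-2,6,6-trimethylcyclohexyl]methyl}-4H-chromen-4-one, via alkylzinc iodide 10 (not isolated), via trimethylsilyl ether 11 (not isolated)
Conditions: Zn dust, LiCl, THF, 40 °C (from 9, 1.5 equiv); then slow addition to 3, Pd(OAc)2 (3 mol %), CPhos (6 mol %), THF/NMP, 25→45 °C; then K2CO3, MeOH, rt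
Reagents that add atoms: none
Why: Negishi cross-coupling in which zinc inserts into the primary C–I bond and the CPhos-ligated palladium catalyst joins the primary alkylzinc to the di-ortho-substituted aryl iodide faster than β-hydride elimination or protonolysis by the chelated 5-hydroxyl; the stereocenters are remote from the reacting carbon and mild methanolysis removes the silyl ether.

Step 7
Reactants: 12 7-(benzyloxy)-2-[3,4-bis(benzyloxy)phenyl]-5-hydroxy-6-{[(1S,2S)-2-hydroxy-2,6,6-trimethylcyclohexyl]methyl}-4H-chromen-4-one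
Product: 13 2-(3,4-dihydroxyphenyl)-5,7-dihydroxy-6-{[(1S,2S)-2-hydroxy-2,6,6-trimethylcyclohexyl]methyl}-4H-chromen-4-one
Conditions: H2 (1 atm), Pd/C (10 %), EtOAc/MeOH (1:1), rt
Reagents that add atoms: none
Why: Hydrogenolysis of the three benzyl ethers over Pd/C is neutral, so the tertiary alcohol (which would ionize and close onto a neighbouring phenol under acid) and the flavone C2–C3 double bond survive; no stereocenter is touched.

**Compound list**
1 | luteolin, 2-(3,4-dihydroxyphenyl)-5,7-dihydroxy-4H-chromen-4-one | O=c1cc(-c2ccc(O)c(O)c2)oc2cc(O)cc(O)c12 | starting material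
2 | 7-(benzyloxy)-2-[3,4-bis(benzyloxy)phenyl]-5-hydroxy-4H-chromen-4-one | O=c1cc(-c2ccc(OCc3ccccc3)c(OCc3ccccc3)c2)oc2cc(OCc3ccccc3)cc(O)c12 | intermediate
3 | 7-(benzyloxy)-2-[3,4-bis(benzyloxy)phenyl]-5-hydroxy-6-iodo-4H-chromen-4-one | O=c1cc(-c2ccc(OCc3ccccc3)c(OCc3ccccc3)c2)oc2cc(OCc3ccccc3)c(I)c(O)c12 | intermediate
4 | geraniol, (2E)-3,7-dimethylocta-2,6-dien-1-ol | CC(C)=CCC/C(C)=C/CO | starting material
5 | tert-butyl (2E)-3,7-dimethylocta-2,6-dien-1-yl carbonate | CC(C)=CCC/C(C)=C/COC(=O)OC(C)(C)C | intermediate
6 | (4aR,8aS)-5,5,8a-trimethylhexahydro-4H-1,3-benzodioxin-2-one, trans-fused cyclic carbonate | CC1(C)CCC[C@](C)(OC(=O)OC2)[C@H]12 | intermediate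
7 | (1S,2R)-2-(hydroxymethyl)-1,3,3-trimethylcyclohexan-1-ol | CC1(C)CCC[C@](C)(O)[C@H]1CO | intermediate
8 | (1S,2S)-2-(iodomethyl)-1,3,3-trimethylcyclohexan-1-ol | CC1(C)CCC[C@](C)(O)[C@H]1CI | intermediate
9 | {[(1S,2S)-2-(iodomethyl)-1,3,3-trimethylcyclohexyl]oxy}trimethylsilane | CC1(C)CCC[C@](C)(O[Si](C)(C)C)[C@H]1CI | intermediate
10 | iodo({(1S,2S)-2,6,6-trimethyl-2-[(trimethylsilyl)oxy]cyclohexyl}methyl)zinc | CC1(C)CCC[C@](C)(O[Si](C)(C)C)[C@H]1C[Zn]I | intermediate
11 | 7-(benzyloxy)-2-[3,4-bis(benzyloxy)phenyl]-5-hydroxy-6-({(1S,2S)-2,6,6-trimethyl-2-[(trimethylsilyl)oxy]cyclohexyl}methyl)-4H-chromen-4-one | CC1(C)CCC[C@](C)(O[Si](C)(C)C)[C@H]1Cc1c(OCc2ccccc2)cc2oc(-c3ccc(OCc4ccccc4)c(OCc4ccccc4)c3)cc(=O)c2c1O | intermediate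
12 | 7-(benzyloxy)-2-[3,4-bis(benzyloxy)phenyl]-5-hydroxy-6-{[(1S,2S)-2-hydroxy-2,6,6-trimethylcyclohexyl]methyl}-4H-chromen-4-one | CC1(C)CCC[C@](C)(O)[C@H]1Cc1c(OCc2ccccc2)cc2oc(-c3ccc(OCc4ccccc4)c(OCc4ccccc4)c3)cc(=O)c2c1O | intermediate
13 | 2-(3,4-dihydroxyphenyl)-5,7-dihydroxy-6-{[(1S,2S)-2-hydroxy-2,6,6-trimethylcyclohexyl]methyl}-4H-chromen-4-one (CNP0257603.1) | CC1(C)CCC[C@](C)(O)[C@H]1Cc1c(O)cc2oc(-c3ccc(O)c(O)c3)cc(=O)c2c1O | target

**Step count and risks**
Total: 7 steps. Longest linear sequence: 5 steps (4 → 5 → 7 → 9 → 12 → 13; the flavone branch 1 → 2 → 3 joins at step 6).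

The three steps most likely to fail:

Step 4 (the proposed new cyclization). The risks are acid cleavage of the Boc group or allylic ionization before ring closure, and insufficient enantiocontrol for so small a substrate. The fallback uses known chemistry, sets out from 5 and comes back at 7. An achiral strong acid (HNTf2, 5 mol %, hexafluoroisopropanol/CH2Cl2, −40 °C) runs the same carbonate-terminated cation–olefin cyclization, which is stereospecific for the trans fusion but gives the racemate. That is 6 together with its enantiomer (4aS,8aR)-5,5,8a-trimethylhexahydro-4H-1,3-benzodioxin-2-one F1. The rigid bicyclic carbonate is resolved by preparative chiral SFC, and 6 is methanolysed (K2CO3, MeOH) to 7.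

Step 5 (iodination next to a free tertiary alcohol). The CH2 carbon is flanked by a ring CH that carries two fully substituted neighbours, so displacement may be slow, and the 1,3-diol may instead give cyclic phosphorane or ether by-products. The fallback sets out from 7 and 3 and comes back at 12, bypassing 8 to 11. The primary alcohol is used directly as a radical precursor. Condensation of 7 with N-phenylbenzoxazolium tetrafluoroborate (pyridine, MTBE) gives 2-{[(1R,2S)-2-hydroxy-2,6,6-trimethylcyclohexyl]methoxy}-3-phenyl-2,3-dihydro-1,3-benzoxazole F2. Under photoredox/nickel dual catalysis ([Ir(ppy)2(dtbbpy)]PF6, NiBr2(dtbbpy), quinuclidine, DMA, blue light) this adduct fragments to the primary alkyl radical, which nickel couples with 3 (deoxygenative arylation of an alcohol) to give 12.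

Step 6 (Negishi coupling). The aryl iodide is flanked by OH and OBn, and the zinc reagent may be lost to protonolysis or β-hydride elimination. The fallback sets out from 8 (isolated after the iodination, without silylation) and 3 and comes back at 12. A nickel-catalysed reductive cross-electrophile coupling (NiBr2(dme), 4,4′-di-tert-butyl-2,2′-bipyridine, Zn, NaI, DMA, 60 °C) joins the two iodides through an alkyl radical, needs no preformed organozinc reagent and tolerates both free hydroxyls. It makes no compound beyond the list (F0).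

**Further compounds**
F1 | step 4 | (4aS,8aR)-5,5,8a-trimethylhexahydro-4H-1,3-benzodioxin-2-one | CC1(C)CCC[C@@](C)(OC(=O)OC2)[C@@H]12
F2 | step 5 | 2-{[(1R,2S)-2-hydroxy-2,6,6-trimethylcyclohexyl]methoxy}-3-phenyl-2,3-dihydro-1,3-benzoxazole | CC1(C)CCC[C@](C)(O)[C@H]1COC1Oc2ccccc2N1c1ccccc1
F0 | step 6 | none | none
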